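The earlier runs and the new flask stem from a simulated flask with made-up constants; scatter was added.

Delta, charged with 1.1 M of substrate, had made 0.372 M of product after 3.00 min, and epsilon 0.0918 M at the same time, so delta had made more than epsilon, but its charge was 7.33 times epsilon's and its product 4.05 times. So the rate bends as substrate rises, and I read that bend as one number. If product made plus a constant times the logarithm of substrate charged over substrate left is equal for two runs of equal time, epsilon and delta give that constant as 0.525 M. This is the crossing concentration, the substrate concentration at which the rate stands at half of its ceiling, the Michaelis constant. The ceiling then reads 0.196 M min⁻¹ from epsilon and 0.199 M min⁻¹ from alpha, a run not used for the constant.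

the same everywhere: gas 100 mM (held)

| charge | substrate | free catalyst | remark | time |
|---|---|---|---|---|
| epsilon | 0.15 M | 4 mM | run made earlier |  |
| alpha | 0.56 M | 4 mM | run made earlier |  |
| delta | 1.1 M | 4 mM | run made earlier |  |
| ash | 0.20 M | 4.0 mM |  | 6.0 min |
| alder | 0.40 M | 4.0 mM |  | 6.0 min |
| maple | 0.80 M | 4.0 mM |  | 6.0 min |
| cedar | 1.5 M | 4.0 mM |  | 6.0 min |

- epsilon (time / min: product / %, substrate / %): 0.833: 20.4, 78.1; 1.50: 36.5, 62.9; 2.50: 53.7, 45.8; 3.00: 61.2, 38.9
- alpha (time / min: product / %, substrate / %): 0.417: 7.3, 92.4; 1.00: 17.1, 82.6; 2.00: 31.8, 66.7; 3.00: 46.3, 52.6
- delta (time / min: product / %, substrate / %): 0.833: 9.6, 89.9; 1.50: 16.9, 81.9; 2.50: 27.1, 71.8; 3.00: 33.8, 66.3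

(readings scatter by 0.5 percentage points)

- what was read earlier has a scatter of 0.5 percentage points, one standard deviation
- at the start none of the gas is in solution
- a reading or a percentage of product counts all its forms, free or not
- the concentration of product that is asked is that of its free form alone
- "hardly changes" means that all values lie within two and a half points (for a concentration: within two and a half percent of the largest)

1. [product] (only what is free in solution) at the end for ash, alder, maple, cedar, in this order
2. the course of these numbers from the first flask to the last (falls, then rises / rises, then falls / rises all the way / hardly changes / falls all the way)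

I turned the question round and asked what a flat or falling row needs. By my reading, ash lies below the crossing and starts at 0.0541 M min⁻¹, while cedar lies above it and starts at 0.145 M min⁻¹, so product counted in every form should rise along the row. A flat row therefore needs free product held at one level below ash's charge of 0.20 M, with the rest out of solution. The catalyst, at 4.0 mM, is far too small to hold that much, and the readings count every form, so they cannot show such a level. I reckoned a rise.

The forecast was 0.17 M, 0.32 M, 0.555 M and 0.78 M, a course that rises all the way, with the words “I expect a rise all the way”.

The flask gave 0.142 M, 0.144 M, 0.149 M and 0.157 M, so the course rises all the way, but across 0.0150 M.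

reagent + free catalyst → catalyst intermediate A (k = 584 M⁻¹ s⁻¹); substrate + catalyst intermediate A → catalyst intermediate B (k = 1.56 M⁻¹ s⁻¹); catalyst intermediate B → free catalyst + product (k = 0.877 s⁻¹); gas ⇌ reagent, rate k4*(csat - [reagent]) (kL = 0.0315 s⁻¹); crystals ⇌ product, rate k5*(cs5 - [product]) while solid is left; crystals form when [product] > cs5 (solubility = 0.140 M, k = 0.114 s⁻¹) Cedar at 6.00 min held product of 52.5% of its charge, and of that charge 42.0% stood as crystals. The crossing concentration can be held against the catalyst too. Ash ended with 0.0291 M of substrate, below 0.525 M, and its resting state was catalyst intermediate A at 95.0%. Cedar ended with 0.710 M, above it, with catalyst intermediate B at 54.6% against 43.2% of catalyst intermediate A.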